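## Retrosynthetic overview

1. Only one ring is made, the 1,4-dioxane ring; both aromatic rings and all carbons come from caffeic acid 1 and sinapic acid 5.
2. Side chains are set first: 1 + amine salt 2 (via 3) gives the catechol Weinreb amide 4 (latent enal); 5 + (2R)-camphorsultam 6 (via 7, 8, 9) gives sinapoyl sultam 10 (latent CH2OH plus chiral controller).
3. Key disconnection: the O–C8′ and O–C7′ bonds of the dioxane ring, both formed in one oxidative phenol coupling of 4 with 10. Radical 8′–O–4 coupling gives quinone methide 11 (sultam sets C8′); 1,6-addition of the neighbouring OH closes the ring trans (sets C7′) to give 12.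
4. Endgame in one flask: hydride cleavage of the sultam (to 13), then Weinreb reduction (via 14) gives target 15.
5. Labels: C7′ is the benzylic carbon, C8′ the carbon bearing C9′; in benzodioxin numbering C2 = C8′ and C3 = C7′.

Assumption: the (2R)-sultam directs the new C8′–O bond to the Cα-re face of 10 (the face it leaves open in non-chelated reactions of its N-enoyl derivatives), giving (2R,3S)-12 and hence the (S,S) target; if the other diastereomer dominates, the same route is run with the (2S)-sultam.

## Route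

Step 1
Reactants: 1 caffeic acid [(E)-3-(3,4-dihydroxyphenyl)prop-2-enoic acid]; 2 N,O-dimethylhydroxylamine hydrochloride
Product: 4 (E)-3-(3,4-dihydroxyphenyl)-N-methoxy-N-methylprop-2-enamide, via caffeoyl benzotriazol-1-yl ester 3 (not isolated)
Conditions: EDC·HCl, HOBt, N-methylmorpholine, DMF, 0 °C → rt
Reagents that add atoms: none
Why: Carbodiimide/HOBt amide coupling (Weinreb amide formation): the amine outcompetes the catechol OH groups for the active ester, so unprotected caffeic acid is acylated at nitrogen only; the E-alkene is untouched and no stereocentre is formed.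

Step 2
Reactants: 5 sinapic acid [(E)-3-(4-hydroxy-3,5-dimethoxyphenyl)prop-2-enoic acid]; 6 (2R)-bornane-10,2-sultam [(1S)-(−)-2,10-camphorsultam]
Product: 10 (2R)-N-[(E)-3-(4-hydroxy-3,5-dimethoxyphenyl)prop-2-enoyl]bornane-10,2-sultam, via bis(trimethylsilyl) sinapate 7 (not isolated), via O-trimethylsilyl sinapoyl chloride 8 (not isolated), via O-trimethylsilyl sinapoyl sultam 9 (not isolated)
Conditions: HMDS, cat. TMSCl, CH2Cl2, reflux, evaporate; (COCl)2, cat. DMF, CH2Cl2, 0 °C → rt, evaporate; add to 6/NaH, THF, 0 °C → rt; 1 M HCl, THF–MeOH, rt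
Reagents that add atoms: none
Why: N-Acylation of Oppolzer's sultam with an acid chloride under transient silyl protection: the silyl ester is converted to the acid chloride under neutral conditions while the hindered aryl silyl ether masks the phenol, the sodium salt of 6 is acylated at nitrogen, and the silyl ether is cleaved in the acidic work-up; E-geometry is kept and no new stereocentre is formed.

Step 3
Reactants: 4 (E)-3-(3,4-dihydroxyphenyl)-N-methoxy-N-methylprop-2-enamide; 10 sinapoyl sultam
Product: 12 (2R)-N-{[(2R,3S)-3-(4-hydroxy-3,5-dimethoxyphenyl)-6-{(E)-3-[methoxy(methyl)amino]-3-oxoprop-1-en-1-yl}-2,3-dihydro-1,4-benzodioxin-2-yl]carbonyl}bornane-10,2-sultam, via quinone methide 11 (not isolated)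
Conditions: Ag2O (3 equiv), 4 (2.5 equiv), toluene–acetone 2:1, rt, dark, Ar; 10 added over 4 h
Reagents that add atoms: none
Why: Proposed new method: biomimetic oxidative phenol coupling (radical 8′–O–4 coupling, then oxa-1,6-addition to a p-quinone methide): Ag2O oxidises both phenols by one electron, the catechol radical couples through O-4 (the oxygen para to the conjugated side chain, as in caffeyl-type lignification) with C8′ of the sinapoyl radical on the Cα-re face left open by the sultam (s-cis enoyl, C=O anti to SO2, one sulfonyl oxygen over the other face), which sets C8′ in quinone methide 11, and the neighbouring 3-OH then adds to C7′ so that aryl and acyl end up trans (diequatorial); the closest known reactions are the Ag2O/Ag2CO3 coupling of catechols with coniferyl or sinapyl alcohol to trans-1,4-benzodioxane neolignans and the camphorsultam-controlled oxidative 8–5 dimerisation of feruloyl amides, and the minor diastereomer and the O-3 regioisomer are removed by chromatography or crystallisation.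

Step 4
Reactants: 12 benzodioxane acyl sultam
Product: 15 (E)-3-[(2S,3S)-3-(4-hydroxy-3,5-dimethoxyphenyl)-2-(hydroxymethyl)-2,3-dihydro-1,4-benzodioxin-6-yl]prop-2-enal, via Weinreb amide alcohol 13 (not isolated), via aluminium hemiaminal 14 (not isolated)
Conditions: LiBH4, MeOH (1 equiv), THF, 0 °C; then i-Bu2AlH, −78 °C; acetone, −78 → 0 °C; aq. potassium sodium tartrate
Reagents that add atoms: none
Why: Reductive cleavage of an N-acyl sultam with LiBH4 (C9′ becomes CH2OH, 6 is released, the Weinreb amide and alkene are left alone) followed by i-Bu2AlH reduction of the Weinreb amide, whose chelated tetrahedral aluminate 14 survives until hydrolysis and then gives the E-enal without over-reduction; C8′ is reduced rather than deprotonated, so both stereocentres are retained (the C2 descriptor changes from R to S only because CH2OH ranks below C3).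

## Compound list

1 | caffeic acid, (E)-3-(3,4-dihydroxyphenyl)prop-2-enoic acid | OC(=O)/C=C/c1ccc(O)c(O)c1 | starting material
2 | N,O-dimethylhydroxylamine hydrochloride | CNOC.Cl | starting material
3 | benzotriazol-1-yl (E)-3-(3,4-dihydroxyphenyl)prop-2-enoate | O=C(/C=C/c1ccc(O)c(O)c1)On1nnc2ccccc12 | intermediate
4 | (E)-3-(3,4-dihydroxyphenyl)-N-methoxy-N-methylprop-2-enamide | CON(C)C(=O)/C=C/c1ccc(O)c(O)c1 | intermediate
5 | sinapic acid, (E)-3-(4-hydroxy-3,5-dimethoxyphenyl)prop-2-enoic acid | COc1cc(/C=C/C(=O)O)cc(OC)c1O | starting material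
6 | (2R)-bornane-10,2-sultam, (3aS,6R,7aR)-8,8-dimethylhexahydro-3H-3a,6-methano-2,1-benzisothiazole 2,2-dioxide | CC1(C)[C@@H]2CC[C@]13CS(=O)(=O)N[C@@H]3C2 | starting material
7 | trimethylsilyl (E)-3-[3,5-dimethoxy-4-(trimethylsilyloxy)phenyl]prop-2-enoate | COc1cc(/C=C/C(=O)O[Si](C)(C)C)cc(OC)c1O[Si](C)(C)C | intermediate
8 | (E)-3-[3,5-dimethoxy-4-(trimethylsilyloxy)phenyl]prop-2-enoyl chloride | COc1cc(/C=C/C(=O)Cl)cc(OC)c1O[Si](C)(C)C | intermediate
9 | (2R)-N-{(E)-3-[3,5-dimethoxy-4-(trimethylsilyloxy)phenyl]prop-2-enoyl}bornane-10,2-sultam | CC1(C)[C@@H]2CC[C@]13CS(=O)(=O)N(C(=O)/C=C/c4cc(OC)c(O[Si](C)(C)C)c(OC)c4)[C@@H]3C2 | intermediate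
10 | (2R)-N-[(E)-3-(4-hydroxy-3,5-dimethoxyphenyl)prop-2-enoyl]bornane-10,2-sultam | CC1(C)[C@@H]2CC[C@]13CS(=O)(=O)N(C(=O)/C=C/c4cc(OC)c(O)c(OC)c4)[C@@H]3C2 | intermediate
11 | (2R)-N-[(2R)-3-(3,5-dimethoxy-4-oxocyclohexa-2,5-dien-1-ylidene)-2-{2-hydroxy-4-[(E)-3-[methoxy(methyl)amino]-3-oxoprop-1-en-1-yl]phenoxy}propanoyl]bornane-10,2-sultam (quinone methide) | CC1(C)[C@@H]2CC[C@]13CS(=O)(=O)N(C(=O)[C@H](Oc4ccc(/C=C/C(=O)N(C)OC)cc4O)C=C5C=C(OC)C(=O)C(OC)=C5)[C@@H]3C2 | intermediate
12 | (2R)-N-{[(2R,3S)-3-(4-hydroxy-3,5-dimethoxyphenyl)-6-{(E)-3-[methoxy(methyl)amino]-3-oxoprop-1-en-1-yl}-2,3-dihydro-1,4-benzodioxin-2-yl]carbonyl}bornane-10,2-sultam | CC1(C)[C@@H]2CC[C@]13CS(=O)(=O)N(C(=O)[C@@H]4Oc5ccc(/C=C/C(=O)N(C)OC)cc5O[C@H]4c6cc(OC)c(O)c(OC)c6)[C@@H]3C2 | intermediate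
13 | (E)-3-[(2S,3S)-3-(4-hydroxy-3,5-dimethoxyphenyl)-2-(hydroxymethyl)-2,3-dihydro-1,4-benzodioxin-6-yl]-N-methoxy-N-methylprop-2-enamide | COc1cc([C@@H]2Oc3cc(/C=C/C(=O)N(C)OC)ccc3O[C@H]2CO)cc(OC)c1O | intermediate
14 | (E)-3-[(2S,3S)-3-(4-hydroxy-3,5-dimethoxyphenyl)-2-(hydroxymethyl)-2,3-dihydro-1,4-benzodioxin-6-yl]-1-[methoxy(methyl)amino]prop-2-en-1-ol, held as its aluminium alkoxide chelate (both carbinol epimers) | COc1cc([C@@H]2Oc3cc(/C=C/C(O)N(C)OC)ccc3O[C@H]2CO)cc(OC)c1O | intermediate
15 | (E)-3-[(2S,3S)-3-(4-hydroxy-3,5-dimethoxyphenyl)-2-(hydroxymethyl)-2,3-dihydro-1,4-benzodioxin-6-yl]prop-2-enal | COc1cc([C@@H]2Oc3cc(/C=C/C=O)ccc3O[C@H]2CO)cc(OC)c1O | target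

## Step count and risks

Total step count: 4 (steps 1 and 2 run in parallel). Longest linear sequence: 3 steps (1 → 4 → 12 → 15, or 5 → 10 → 12 → 15).

Most likely to fail, in order:

Step 3 (cross-coupling). The risks are homo-coupling of either phenol, O-3 versus O-4 regiochemistry, and only moderate facial control by the sultam. The fallback leaves the auxiliary out of the ring-forming step. It sets out from 4: Ag2CO3 (toluene–acetone, 55 °C) and commercial sinapyl alcohol give, by the well-tried alcohol version of the same coupling, the racemic trans-benzodioxane Weinreb amide alcohol F2. Preparative chromatography on a chiral stationary phase (amylose tris(3,5-dimethylphenylcarbamate), CO2/MeOH) separates the enantiomers. The (2S,3S)-enantiomer is compound 13, where the route is rejoined (i-Bu2AlH part of step 4).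

Step 4 (double reduction in one flask). The risks are incomplete sultam cleavage before the i-Bu2AlH stage, leftover borohydride reducing the enal at the quench, and 1,4-reduction. The fallback is a redox detour instead of differentiation. It sets out from 12: LiAlH4 (THF, 0 °C), then NaBH4/CeCl3·7H2O (MeOH, 0 °C) on the crude product, takes both acyl groups down to the triol (E)-3-[(2S,3S)-3-(4-hydroxy-3,5-dimethoxyphenyl)-2-(hydroxymethyl)-2,3-dihydro-1,4-benzodioxin-6-yl]prop-2-en-1-ol F3. The cinnamyl alcohol alone is then oxidised (DDQ, 1.05 equiv, THF, 0 °C, or activated MnO2, acetone) to give 15, where it comes back to the route.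

Step 2 (one-pot acylation). The risks are loss of the aryl silyl ether during acid chloride formation (giving ester oligomers) and silyl transfer to the sultam anion. The fallback makes the C7′–aryl bond instead of the N–acyl bond. It sets out from 6: NaH/acryloyl chloride (toluene, 0 °C) gives (2R)-N-acryloylbornane-10,2-sultam F1. A Heck reaction with commercial 4-bromo-2,6-dimethoxyphenol (Pd(OAc)2, P(o-tol)3, Et3N, DMF, 90 °C; free phenols are tolerated) gives the E-enoyl sultam 10, where the route is rejoined.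

## Further compounds

F1 | step 2 | (2R)-N-acryloylbornane-10,2-sultam | CC1(C)[C@@H]2CC[C@]13CS(=O)(=O)N(C(=O)C=C)[C@@H]3C2
F2 | step 3 | racemic trans-(E)-3-[3-(4-hydroxy-3,5-dimethoxyphenyl)-2-(hydroxymethyl)-2,3-dihydro-1,4-benzodioxin-6-yl]-N-methoxy-N-methylprop-2-enamide (1:1 mixture of 13 and its enantiomer) | COc1cc([C@@H]2Oc3cc(/C=C/C(=O)N(C)OC)ccc3O[C@H]2CO)cc(OC)c1O.COc1cc([C@H]2Oc3cc(/C=C/C(=O)N(C)OC)ccc3O[C@@H]2CO)cc(OC)c1O
F3 | step 4 | (E)-3-[(2S,3S)-3-(4-hydroxy-3,5-dimethoxyphenyl)-2-(hydroxymethyl)-2,3-dihydro-1,4-benzodioxin-6-yl]prop-2-en-1-ol | COc1cc([C@@H]2Oc3cc(/C=C/CO)ccc3O[C@H]2CO)cc(OC)c1O
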